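**Assumption:** Albanin A has no stereocentres and no stereogenic double bond (the prenyl alkene carries two identical methyl groups), so it is achiral and no stereocontrol is needed.

## Retrosynthetic overview

1. Albanin A (11) ⇐ its tetra-MOM ether 10, by global deprotection as the last step.
2. Pyranone C ring (C3–C4 and O1–C2 bonds) ⇐ Rh(III) aldehyde C–H activation/[4+2] annulation of salicylaldehyde 4 (A ring + C4) with aryl prenyl alkyne 9 (B ring + C2/C3 + prenyl).
3. Alkyne 9 ⇐ Sonogashira coupling of aryl iodide 5 with enyne 8; 8 ⇐ prenyl bromide + ethynylmagnesium bromide.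
4. Aldehyde 4 ⇐ ortho-formylation of phenol 3 ⇐ Ir C–H borylation/oxidation of bis-MOM resorcinol 2; iodide 5 ⇐ iodination of the same 2.
5. Ring order: A and B rings both come from resorcinol; the C ring is formed last in the annulation.

## Route

**Step 1**
Reactants: 1, resorcinol
Product: 2, 1,3-bis(methoxymethoxy)benzene
Conditions: NaH (2.5 equiv), MOMCl (2.4 equiv), DMF, 0 °C → rt
Reagents that add atoms: chloromethyl methyl ether (MOMCl), COCCl
Why: Williamson-type O-alkylation of the bis-phenoxide gives the bis-acetal, which is stable to all later basic and organometallic steps.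

**Step 2**
Reactants: 2, 1,3-bis(methoxymethoxy)benzene
Product: 3, 3,5-bis(methoxymethoxy)phenol
Conditions: [Ir(OMe)(cod)]2 (1 mol%), dtbpy (2 mol%), B2pin2, THF, 80 °C; then 2 M NaOH, 30% H2O2, 0 °C → rt (one pot, aryl-Bpin not isolated)
Reagents that add atoms: hydrogen peroxide, OO
Why: Sterically controlled Ir-catalysed C–H borylation occurs only at C5 (the one C–H with no ortho substituent), and basic peroxide oxidation of the aryl boronate gives the phenol without touching the MOM acetals.

**Step 3**
Reactants: 3, 3,5-bis(methoxymethoxy)phenol
Product: 4, 2-hydroxy-4,6-bis(methoxymethoxy)benzaldehyde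
Conditions: MgCl2 (2 equiv), Et3N (4 equiv), (CH2O)n (6 equiv), MeCN, reflux
Reagents that add atoms: paraformaldehyde (formaldehyde), C=O
Why: Magnesium phenoxide-directed ortho-formylation (Casnati–Skattebøl) delivers CHO exclusively ortho to the free OH; the two ortho positions are equivalent, so one isomer forms.

**Step 4**
Reactants: 2, 1,3-bis(methoxymethoxy)benzene
Product: 5, 1-iodo-2,4-bis(methoxymethoxy)benzene
Conditions: NIS (1.0 equiv), MeCN, 0 °C → rt, dark
Reagents that add atoms: N-iodosuccinimide, O=C1CCC(=O)N1I
Why: Electrophilic aromatic iodination of the resorcinol diether goes at C4 (ortho/para to the two alkoxy groups, not the hindered C2) under neutral conditions that MOM tolerates.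

**Step 5**
Reactants: 6, prenyl bromide (1-bromo-3-methylbut-2-ene); 7, ethynylmagnesium bromide
Product: 8, 5-methylhex-4-en-1-yne
Conditions: 7 (1.3 equiv, 0.5 M in THF), CuCl (5 mol%), THF, 0 → 40 °C; product distilled and used as a titrated solution (volatile)
Reagents that add atoms: none
Why: Cu(I)-catalysed alkynyl Grignard/allyl halide coupling attacks the unhindered primary terminus of the prenyl electrophile (SN2 sense) to give the skipped enyne.

**Step 6**
Reactants: 5, 1-iodo-2,4-bis(methoxymethoxy)benzene; 8, 5-methylhex-4-en-1-yne
Product: 9, 1-(5-methylhex-4-en-1-yn-1-yl)-2,4-bis(methoxymethoxy)benzene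
Conditions: PdCl2(PPh3)2 (2 mol%), CuI (4 mol%), Et3N/THF, 40 °C, 8 (1.5 equiv)
Reagents that add atoms: none
Why: Sonogashira coupling of an aryl iodide with a terminal alkyne; the mild amine base does not isomerise the 1,4-enyne and the trisubstituted alkene is inert to Pd(0).

**Step 7 (key step)**
Reactants: 4, 2-hydroxy-4,6-bis(methoxymethoxy)benzaldehyde; 9, 1-(5-methylhex-4-en-1-yn-1-yl)-2,4-bis(methoxymethoxy)benzene
Product: 10, 2-[2,4-bis(methoxymethoxy)phenyl]-5,7-bis(methoxymethoxy)-3-(3-methylbut-2-en-1-yl)-4H-chromen-4-one
Conditions: [Cp*RhCl2]2 (2.5 mol%), Cu(OAc)2 (2.2 equiv), NaOAc (1 equiv), DCE, 80 °C, N2, 9 (1.2 equiv)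
Reagents that add atoms: none
Why: Proposed new method: an oxidative Rh(III) aldehyde C–H activation/[4+2] annulation using a skipped enyne (aryl prenyl alkyne) and a 2,6-dioxygenated salicylaldehyde, a substrate pairing not yet demonstrated, to give the 3-prenylflavone directly; the phenoxide-bound Cp*Rh(III) cleaves the formyl C–H by acetate-assisted metalation to a five-membered acyl rhodacycle, the alkyne inserts into the Rh–acyl bond with Rh ending on the aryl-bearing carbon (aryl-stabilised, possibly reinforced by chelation from the ortho-OMOM oxygen), C–O reductive elimination then places O1 on the aryl carbon (C2-aryl, C3-prenyl) and Cu(II) reoxidises Rh(I), while the remote trisubstituted alkene should not insert and the acetate buffer protects the MOM groups; the closest known reaction is the Rh/Cu oxidative annulation of salicylaldehydes with diaryl, dialkyl and simple aryl–alkyl alkynes to 2,3-disubstituted chromones.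

**Step 8**
Reactants: 10, tetra-MOM 3-prenylflavone
Product: 11, Albanin A (5,7-dihydroxy-2-(2,4-dihydroxyphenyl)-3-(3-methylbut-2-en-1-yl)-4H-chromen-4-one)
Conditions: 3 M aq HCl/MeOH (1:5), 45 °C, monitored and stopped at full conversion
Reagents that add atoms: none
Why: Acid-catalysed acetal methanolysis removes all four aryl MOM ethers under conditions too mild to protonate the trisubstituted prenyl alkene at a competitive rate.

## Compound list

1 | resorcinol | Oc1cccc(O)c1 | starting material
2 | 1,3-bis(methoxymethoxy)benzene | COCOc1cccc(OCOC)c1 | intermediate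
3 | 3,5-bis(methoxymethoxy)phenol | COCOc1cc(O)cc(OCOC)c1 | intermediate
4 | 2-hydroxy-4,6-bis(methoxymethoxy)benzaldehyde | COCOc1cc(O)c(C=O)c(OCOC)c1 | intermediate
5 | 1-iodo-2,4-bis(methoxymethoxy)benzene | COCOc1ccc(I)c(OCOC)c1 | intermediate
6 | prenyl bromide (1-bromo-3-methylbut-2-ene) | CC(C)=CCBr | starting material
7 | ethynylmagnesium bromide | C#C[Mg]Br | starting material
8 | 5-methylhex-4-en-1-yne | CC(C)=CCC#C | intermediate
9 | 1-(5-methylhex-4-en-1-yn-1-yl)-2,4-bis(methoxymethoxy)benzene | COCOc1ccc(C#CCC=C(C)C)c(OCOC)c1 | intermediate
10 | 2-[2,4-bis(methoxymethoxy)phenyl]-5,7-bis(methoxymethoxy)-3-(3-methylbut-2-en-1-yl)-4H-chromen-4-one | CC(C)=CCc1c(-c2ccc(OCOC)cc2OCOC)oc2cc(OCOC)cc(OCOC)c2c1=O | intermediate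
11 | Albanin A | CC(C)=CCc1c(-c2ccc(O)cc2O)oc2cc(O)cc(O)c2c1=O | target

## Step count

- Total steps: 8 (the one-pot borylation/oxidation is counted as one step).
- Longest linear sequence: 5 steps (1 → 2 → 3 → 7 → 8, or equally 1 → 4 → 6 → 7 → 8).

## Steps most likely to fail

1. **Step 7 (proposed new annulation).** Risks are decarbonylation of the hindered acyl-rhodium (giving a benzofuran), wrong alkyne regiochemistry, and isomerisation or allylic activation of the skipped enyne. Known-chemistry fallback:
   - Sonogashira couple 5 with TMS-acetylene and desilylate to 2,4-bis(methoxymethoxy)phenylacetylene.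
   - Add its lithium acetylide to O-protected 4 and oxidise with MnO2 to the ynone.
   - Unmask the phenol and cyclise 6-endo with amine base to the 3-H flavone.
   - Iodinate C3 (LDA, then I2).
   - Install prenyl by Pd-catalysed, linear-selective Suzuki coupling with prenyl-Bpin.

2. **Step 8 (global MOM removal).** The risk is acid-mediated hydration of the prenyl alkene or its cyclisation onto the 2'-OH or 5-OH. Fallback: run the whole sequence with SEM ethers (SEMCl in step 1) and deprotect with fluoride (TBAF, DMPU, 60–80 °C), so no cationic chemistry occurs near the prenyl group.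

3. **Step 5 (enyne 8).** Risks are SN2' (branched) product and loss of the volatile enyne on isolation. Fallback: alkylate lithiated trimethylsilylacetylene with prenyl bromide (uncatalysed SN2, THF/DMPU) to the non-volatile TMS-enyne, then do a one-pot CsF-mediated desilylative (sila-)Sonogashira coupling with 5 in step 6; the step count is unchanged.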